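**Strategy.** The route rests on opening the 1,2-dioxane between its ring methylene C5 and the quaternary peroxide carbon C6. C6 is a ketal-level carbon (bonded to O1 of the O1–O2 unit), and the C4 methyl can be stored as an exocyclic methylene. The ring is therefore closed by an acid-catalysed peroxycarbenium/allylsilane (Hosomi–Sakurai-type) cyclisation. In one operation it forges the C5–C6 bond, creates the C6 stereocentre and funnels both epimers of an acyclic mixed peroxyketal into one ring. The precursor is an open-chain methoxy peroxyketal of the complete side-chain methyl ketone, O-linked to a (3S)-allylic carbon that carries a 2-(trimethylsilylmethyl)allyl unit and the ester arm.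

Key step: step 10

Assumption: ring locants O1–O2–C3–C4–C5–C6 of the target are used throughout, also for open-chain precursors; for the catalytic asymmetric steps 1, 3, 7 and 10 the catalyst antipode written is taken to give the configuration drawn, and the other antipode is used if a first run shows the opposite sense.

Step 1
Reactants: 1 (E)-but-2-enal; 2 potassium (E)-trifluoro(2-phenylethenyl)borate
Product: 3 (3S,4E)-3-methyl-5-phenylpent-4-enal
Conditions: (2R,5R)-5-benzyl-2-tert-butyl-3-methylimidazolidin-4-one·HCl (20 mol%), HF (1 equiv), DME, −20 °C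
Reagents that add atoms: none
Why: Iminium-catalysed conjugate addition of an alkenyltrifluoroborate to an enal, in which the imidazolidinone shields one face of the E-iminium ion so that the styryl group is delivered to give the 3S centre.

Step 2
Reactants: 3 (3S,4E)-3-methyl-5-phenylpent-4-enal; 4 2,2'-methylenebis(4,4,5,5-tetramethyl-1,3,2-dioxaborolane)
Product: 6 4,4,5,5-tetramethyl-2-[(1E,4S,5E)-4-methyl-6-phenylhexa-1,5-dien-1-yl]-1,3,2-dioxaborolane, via lithiated diborylmethane 5 (not isolated)
Conditions: lithium 2,2,6,6-tetramethylpiperidide, THF, 0 °C; then 3, −78 °C → rt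
Reagents that add atoms: none
Why: Boron–Wittig olefination, in which the α-boryl carbanion adds to the aldehyde and syn B–O elimination should give the E-alkenylboronate; the stereocentre is β to the carbonyl and is not touched.

Step 3
Reactants: 6 the alkenylboronate; 7 (E)-pent-3-en-2-one
Product: 8 (4R,5E,8S,9E)-4,8-dimethyl-10-phenyldeca-5,9-dien-2-one
Conditions: [RhCl(C2H4)2]2 (2.5 mol%), (S)-BINAP (6 mol%), KOH (aq, 0.5 equiv), 1,4-dioxane/H2O, 40 °C
Reagents that add atoms: none
Why: Rhodium-catalysed asymmetric 1,4-addition of an alkenylboron reagent to an enone (Hayashi–Miyaura reaction), in which the chiral bisphosphine selects the enone face and sets 4R under catalyst control, independent of the remote 8S centre.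

Step 4
Reactants: 8 (4R,5E,8S,9E)-4,8-dimethyl-10-phenyldeca-5,9-dien-2-one
Product: 9 [(1E,3S,5E,7R)-9,9-dimethoxy-3,7-dimethyldeca-1,5-dien-1-yl]benzene
Conditions: HC(OMe)3, MeOH, pyridinium p-toluenesulfonate (cat.), rt; Et3N quench
Reagents that add atoms: trimethyl orthoformate COC(OC)OC; methanol CO
Why: Acid-catalysed ketalisation driven by the orthoester as water scavenger; no stereocentre is affected.

Step 5
Reactants: 9 the dimethyl ketal
Product: 10 [(1E,3S,5E,7R)-9-hydroperoxy-9-methoxy-3,7-dimethyldeca-1,5-dien-1-yl]benzene (both epimers at the ketal carbon)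
Conditions: H2O2 (anhydrous, in Et2O, excess), pyridinium p-toluenesulfonate (cat.), 0 °C; NaHCO3 quench
Reagents that add atoms: hydrogen peroxide OO
Why: Acid-catalysed perhydrolysis of a ketal (exchange of one methoxy group for hydroperoxide via the methoxycarbenium ion), the standard access to α-alkoxy hydroperoxides; the new ketal centre needs no control because step 10 flattens it again.

Step 6
Reactants: 11 (2-bromoprop-2-en-1-yl)trimethylsilane; 12 prop-2-enal
Product: 13 (2E)-4-[(trimethylsilyl)methyl]penta-2,4-dienal
Conditions: Pd(OAc)2 (5 mol%), NaHCO3, n-Bu4NCl, DMF, 40 °C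
Reagents that add atoms: none
Why: Heck reaction of an alkenyl bromide with acrolein under phosphine-free conditions, where syn insertion and syn β-hydride elimination give the 2E-dienal and the allylsilane should survive the near-neutral medium.

Step 7
Reactants: 10 the α-methoxy hydroperoxide; 13 (2E)-4-[(trimethylsilyl)methyl]penta-2,4-dienal
Product: 14 (3S)-3-{[(4R,5E,8S,9E)-2-methoxy-4,8-dimethyl-10-phenyldeca-5,9-dien-2-yl]peroxy}-4-[(trimethylsilyl)methyl]pent-4-enal (both epimers at the ketal carbon)
Conditions: (S)-2-[diphenyl(trimethylsilyloxy)methyl]pyrrolidine (10 mol%), PhCO2H (10 mol%), toluene, 0 °C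
Reagents that add atoms: none
Why: Iminium-catalysed asymmetric β-peroxidation of an enal by a tertiary α-alkoxy hydroperoxide (organocatalytic oxa-Michael addition), in which the diarylprolinol silyl ether blocks one face of the iminium ion so that the O2–C3 bond forms with 3S configuration, and the acid co-catalyst protonates the enamine before it can close to an epoxide.

Step 8
Reactants: 14 the β-peroxy aldehyde
Product: 15 (3S)-3-{[(4R,5E,8S,9E)-2-methoxy-4,8-dimethyl-10-phenyldeca-5,9-dien-2-yl]peroxy}-4-[(trimethylsilyl)methyl]pent-4-enoic acid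
Conditions: NaClO2, NaH2PO4, 2-methylbut-2-ene (excess), t-BuOH/H2O, 0 °C
Reagents that add atoms: sodium chlorite [Na+].[O-]Cl=O
Why: Pinnick oxidation under buffered, non-basic conditions that avoid β-elimination of the peroxide, with the alkene scavenger protecting the allylsilane and the styrene from hypochlorite.

Step 9
Reactants: 15 the peroxy acid
Product: 16 methyl (3S)-3-{[(4R,5E,8S,9E)-2-methoxy-4,8-dimethyl-10-phenyldeca-5,9-dien-2-yl]peroxy}-4-[(trimethylsilyl)methyl]pent-4-enoate
Conditions: Me3SiCHN2, toluene/MeOH, 0 °C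
Reagents that add atoms: (trimethylsilyl)diazomethane C[Si](C)(C)C=[N+]=[N-]
Why: Neutral O-methylation of a carboxylic acid with a diazoalkane, chosen because base would trigger retro-oxa-Michael loss of the peroxide.

Step 10
Reactants: 16 the peroxyketal ester
Product: 18 methyl 2-[(3S,6S)-6-[(2R,3E,6S,7E)-2,6-dimethyl-8-phenylocta-3,7-dien-1-yl]-6-methyl-4-methylidene-1,2-dioxan-3-yl]acetate, via peroxycarbenium ion 17 (not isolated)
Conditions: chiral imidodiphosphorimidate Brønsted acid [(S,S)-antipode, 3,3'-diaryl-BINOL backbones, N-triflyl] (5 mol%), CH2Cl2, −78 °C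
Reagents that add atoms: none
Why: Proposed new method: the strong chiral acid removes the methoxy group of either peroxyketal epimer to give the same planar peroxycarbenium ion 17 paired with the confined chiral anion, C6 of which is attacked by the γ-carbon C5 of the tethered allylsilane, and anti SE2' loss of silicon leaves the 4-methylidene group while the methanol released turns the silylated catalyst over (closest known reaction types: Lewis-acid-mediated cyclisation of unsaturated monoperoxyketals through peroxycarbenium ions, and imidodiphosphorimidate-catalysed asymmetric Hosomi–Sakurai and Prins reactions of oxocarbenium ions). The 1,2-dioxane closes in a 6-endo-trig mode at the C4=C5 alkene with the C6=O1 bond of the cation inside the forming ring (Prins-type chair). The only new stereocentre is C6: the chair should place the C3 ester arm equatorial, because the C–Si bond must stand anti to the incoming C6 and would clash with an axial arm, so the configuration at C6 depends on which of CH3 and the branched CH2R chain sits syn to O2 in the cation. These two groups differ too little for the substrate to decide, and this facial selectivity is what the step needs: the confined counter-anion is asked to seat the small methyl group in its pocket (syn to O2, axial) and leave the long chain outside (equatorial), which gives 6S. Because the two geometric forms of 17 are close in energy and interconvert through reversible capture by methanol or the anion, catalyst control is not opposed by the substrate. Attack of the side-chain alkenes on 17 should not compete with the far more nucleophilic allylsilane in a six-membered transition state.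

Step 11
Reactants: 18 the 4-methylidene-1,2-dioxane
Product: 19 methyl 2-[(3S,4S,6S)-6-[(2R,3E,6S,7E)-2,6-dimethyl-8-phenylocta-3,7-dien-1-yl]-4,6-dimethyl-1,2-dioxan-3-yl]acetate
Conditions: H2 (1 atm), RhCl(PPh3)3 (5 mol%), toluene, rt, stopped when 18 is consumed
Reagents that add atoms: none
Why: Homogeneous hydrogenation with RhCl(PPh3)3, which reduces unhindered 1,1-disubstituted alkenes much faster than α-branched trans-1,2-disubstituted ones and is expected to leave the hindered dialkyl peroxide intact; in the chair with the C3 arm and the C6 chain equatorial the axial C6 methyl blocks one face, so hydrogen should add from the other and place the new C4 methyl cis to both the arm and the C6 methyl (4S).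

Step 12
Reactants: 19 the methyl ester
Product: 21 2-[(3S,4S,6S)-6-[(2R,3E,6S,7E)-2,6-dimethyl-8-phenylocta-3,7-dien-1-yl]-4,6-dimethyl-1,2-dioxan-3-yl]acetic acid, via lithium carboxylate 20 (not isolated)
Conditions: LiOH, THF/MeOH/H2O, 0 °C; then 1 M HCl to pH 3
Reagents that add atoms: lithium hydroxide [Li+].[OH-]
Why: Saponification of the methyl ester by acyl–oxygen cleavage at low temperature, conditions under which 1,2-dioxane-3-acetates are expected to keep the O–O bond and the C3 configuration.

**Compound list**

1 | (E)-but-2-enal | C/C=C/C=O | starting material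
2 | potassium (E)-trifluoro(2-phenylethenyl)borate | [K+].F[B-](F)(F)/C=C/c1ccccc1 | starting material
3 | (3S,4E)-3-methyl-5-phenylpent-4-enal | C[C@H](/C=C/c1ccccc1)CC=O | intermediate
4 | 2,2'-methylenebis(4,4,5,5-tetramethyl-1,3,2-dioxaborolane) | CC1(C)OB(CB2OC(C)(C)C(C)(C)O2)OC1(C)C | starting material
5 | lithium bis(4,4,5,5-tetramethyl-1,3,2-dioxaborolan-2-yl)methanide | [Li+].[CH-](B1OC(C)(C)C(C)(C)O1)B1OC(C)(C)C(C)(C)O1 | intermediate
6 | 4,4,5,5-tetramethyl-2-[(1E,4S,5E)-4-methyl-6-phenylhexa-1,5-dien-1-yl]-1,3,2-dioxaborolane | C[C@H](/C=C/c1ccccc1)C/C=C/B1OC(C)(C)C(C)(C)O1 | intermediate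
7 | (E)-pent-3-en-2-one | C/C=C/C(C)=O | starting material
8 | (4R,5E,8S,9E)-4,8-dimethyl-10-phenyldeca-5,9-dien-2-one | C[C@H](/C=C/c1ccccc1)C/C=C/[C@H](C)CC(C)=O | intermediate
9 | [(1E,3S,5E,7R)-9,9-dimethoxy-3,7-dimethyldeca-1,5-dien-1-yl]benzene | C[C@H](/C=C/c1ccccc1)C/C=C/[C@H](C)CC(C)(OC)OC | intermediate
10 | [(1E,3S,5E,7R)-9-hydroperoxy-9-methoxy-3,7-dimethyldeca-1,5-dien-1-yl]benzene (both epimers at C9) | C[C@H](/C=C/c1ccccc1)C/C=C/[C@H](C)CC(C)(OC)OO | intermediate
11 | (2-bromoprop-2-en-1-yl)trimethylsilane | C=C(Br)C[Si](C)(C)C | starting material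
12 | prop-2-enal | C=CC=O | starting material
13 | (2E)-4-[(trimethylsilyl)methyl]penta-2,4-dienal | O=C/C=C/C(=C)C[Si](C)(C)C | intermediate
14 | (3S)-3-{[(4R,5E,8S,9E)-2-methoxy-4,8-dimethyl-10-phenyldeca-5,9-dien-2-yl]peroxy}-4-[(trimethylsilyl)methyl]pent-4-enal (both ketal epimers) | C[C@H](/C=C/c1ccccc1)C/C=C/[C@H](C)CC(C)(OC)OO[C@@H](CC=O)C(=C)C[Si](C)(C)C | intermediate
15 | (3S)-3-{[(4R,5E,8S,9E)-2-methoxy-4,8-dimethyl-10-phenyldeca-5,9-dien-2-yl]peroxy}-4-[(trimethylsilyl)methyl]pent-4-enoic acid (both ketal epimers) | C[C@H](/C=C/c1ccccc1)C/C=C/[C@H](C)CC(C)(OC)OO[C@@H](CC(=O)O)C(=C)C[Si](C)(C)C | intermediate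
16 | methyl (3S)-3-{[(4R,5E,8S,9E)-2-methoxy-4,8-dimethyl-10-phenyldeca-5,9-dien-2-yl]peroxy}-4-[(trimethylsilyl)methyl]pent-4-enoate (both ketal epimers) | C[C@H](/C=C/c1ccccc1)C/C=C/[C@H](C)CC(C)(OC)OO[C@@H](CC(=O)OC)C(=C)C[Si](C)(C)C | intermediate
17 | peroxycarbenium ion from 16 by loss of methoxide (O1=C6 cation, counter-anion of the catalyst) | C[C@H](/C=C/c1ccccc1)C/C=C/[C@H](C)CC(C)=[O+]O[C@@H](CC(=O)OC)C(=C)C[Si](C)(C)C | intermediate
18 | methyl 2-[(3S,6S)-6-[(2R,3E,6S,7E)-2,6-dimethyl-8-phenylocta-3,7-dien-1-yl]-6-methyl-4-methylidene-1,2-dioxan-3-yl]acetate | C[C@H](/C=C/c1ccccc1)C/C=C/[C@H](C)C[C@@]1(C)CC(=C)[C@H](CC(=O)OC)OO1 | intermediate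
19 | methyl 2-[(3S,4S,6S)-6-[(2R,3E,6S,7E)-2,6-dimethyl-8-phenylocta-3,7-dien-1-yl]-4,6-dimethyl-1,2-dioxan-3-yl]acetate | C[C@H](/C=C/c1ccccc1)C/C=C/[C@H](C)C[C@@]1(C)C[C@H](C)[C@H](CC(=O)OC)OO1 | intermediate
20 | lithium 2-[(3S,4S,6S)-6-[(2R,3E,6S,7E)-2,6-dimethyl-8-phenylocta-3,7-dien-1-yl]-4,6-dimethyl-1,2-dioxan-3-yl]acetate | [Li+].C[C@H](/C=C/c1ccccc1)C/C=C/[C@H](C)C[C@@]1(C)C[C@H](C)[C@H](CC(=O)[O-])OO1 | intermediate
21 | 2-[(3S,4S,6S)-6-[(2R,3E,6S,7E)-2,6-dimethyl-8-phenylocta-3,7-dien-1-yl]-4,6-dimethyl-1,2-dioxan-3-yl]acetic acid | C[C@H](/C=C/c1ccccc1)C/C=C/[C@H](C)C[C@@]1(C)C[C@H](C)[C@H](CC(=O)O)OO1 | target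

**Step count and risks**

Total step count: 12. Longest linear sequence: 11 steps (steps 1–5 and 7–12); step 6 is a one-step side branch.

Steps most likely to fail:

1. Step 10 (Proposed new method). The chiral anion may fail to tell the methyl face from the chain face of the cation, the large substrate may not fit the confined acid, or the allylsilane may be protodesilylated before ionisation. The fallback gives up reagent control and uses the established achiral closure followed by separation. It sets out from 16, which is treated with catalytic Me3SiOSO2CF3 and 2,6-di-tert-butyl-4-methylpyridine (or with SnCl4) in CH2Cl2 at −78 °C. This known peroxycarbenium/allylsilane cyclisation should give 18 together with its C6 epimer, methyl 2-[(3S,6R)-6-[(2R,3E,6S,7E)-2,6-dimethyl-8-phenylocta-3,7-dien-1-yl]-6-methyl-4-methylidene-1,2-dioxan-3-yl]acetate F1. F1 is removed by chromatography, and the route is rejoined at 18.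

2. Step 7. The large, polyunsaturated hydroperoxide may add with poor facial control, add at the terminal carbon of the dienal (1,6-addition), or be consumed by enamine-mediated epoxidation with loss of ketone 8. The fallback forms the O2–C3 bond with a small hydroperoxide and joins the two halves later by trans-ketalisation. It sets out from 13, which is peroxidised under the same aminocatalysis with 2-hydroperoxy-2-methoxypropane F2 (from 2-methoxypropene and H2O2) to give (3S)-3-[(2-methoxypropan-2-yl)peroxy]-4-[(trimethylsilyl)methyl]pent-4-enal F3. Pinnick oxidation gives (3S)-3-[(2-methoxypropan-2-yl)peroxy]-4-[(trimethylsilyl)methyl]pent-4-enoic acid F4, and Me3SiCHN2 gives methyl (3S)-3-[(2-methoxypropan-2-yl)peroxy]-4-[(trimethylsilyl)methyl]pent-4-enoate F5. AcOH/H2O/THF releases methyl (3S)-3-hydroperoxy-4-[(trimethylsilyl)methyl]pent-4-enoate F6. Exchange of F6 with ketal 9 under pyridinium p-toluenesulfonate catalysis rejoins the route at 16.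

3. Step 11. The side-chain alkenes may be over-reduced, the exocyclic alkene may migrate into the ring before reduction, or hydrogen may be delivered to the wrong face. The fallback replaces catalytic hydrogenation by hydroboration and radical protodeboronation, which discriminates the 1,1-disubstituted alkene more strongly. It sets out from 18, which is treated with catecholborane and catalytic N,N-dimethylacetamide in CH2Cl2 at rt to give, from the same open face, methyl 2-[(3S,4S,6S)-4-[(1,3,2-benzodioxaborol-2-yl)methyl]-6-[(2R,3E,6S,7E)-2,6-dimethyl-8-phenylocta-3,7-dien-1-yl]-6-methyl-1,2-dioxan-3-yl]acetate F7. Radical-chain protodeboronation of F7 with 4-tert-butylcatechol under air rejoins the route at 19.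

Further compounds
F1 | step 10 | methyl 2-[(3S,6R)-6-[(2R,3E,6S,7E)-2,6-dimethyl-8-phenylocta-3,7-dien-1-yl]-6-methyl-4-methylidene-1,2-dioxan-3-yl]acetate | C[C@H](/C=C/c1ccccc1)C/C=C/[C@H](C)C[C@]1(C)CC(=C)[C@H](CC(=O)OC)OO1
F2 | step 7 | 2-hydroperoxy-2-methoxypropane | COC(C)(C)OO
F3 | step 7 | (3S)-3-[(2-methoxypropan-2-yl)peroxy]-4-[(trimethylsilyl)methyl]pent-4-enal | COC(C)(C)OO[C@@H](CC=O)C(=C)C[Si](C)(C)C
F4 | step 7 | (3S)-3-[(2-methoxypropan-2-yl)peroxy]-4-[(trimethylsilyl)methyl]pent-4-enoic acid | COC(C)(C)OO[C@@H](CC(=O)O)C(=C)C[Si](C)(C)C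
F5 | step 7 | methyl (3S)-3-[(2-methoxypropan-2-yl)peroxy]-4-[(trimethylsilyl)methyl]pent-4-enoate | COC(C)(C)OO[C@@H](CC(=O)OC)C(=C)C[Si](C)(C)C
F6 | step 7 | methyl (3S)-3-hydroperoxy-4-[(trimethylsilyl)methyl]pent-4-enoate | OO[C@@H](CC(=O)OC)C(=C)C[Si](C)(C)C
F7 | step 11 | methyl 2-[(3S,4S,6S)-4-[(1,3,2-benzodioxaborol-2-yl)methyl]-6-[(2R,3E,6S,7E)-2,6-dimethyl-8-phenylocta-3,7-dien-1-yl]-6-methyl-1,2-dioxan-3-yl]acetate | C[C@H](/C=C/c1ccccc1)C/C=C/[C@H](C)C[C@@]1(C)C[C@H](CB2Oc3ccccc3O2)[C@H](CC(=O)OC)OO1
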